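## Structural features

The target **21** is the 2-oxo-2H-chromen-7-yl (umbelliferyl) ether of a tetrasubstituted cyclohexene. The carbocycle is numbered here C1 (CH with isopropenyl), C2=C3 (ring alkene, methyl on C3), C4 (CH with the CH2–OAr arm), C5 (quaternary: methyl and CH2CH2CO2H) and C6 (CH2). There are three stereocentres: C4 and C5 are neighbours, and C1 is 1,3 to C5 and 1,4 to C4. With C1→C6 drawn clockwise, the isopropenyl group, the CH2O arm and the propanoic acid chain lie on the lower face and the C5 methyl on the upper face; this is (1R,2R,5S) in the IUPAC numbering of the cyclohexene. The fragile parts are the coumarin lactone (attacked by hydroxide, hydride and conjugate reductants), the acid-sensitive isopropenyl group of the skipped diene, the doubly allylic C1–H and the free acid. The real difficulty is the all-carbon quaternary C5 next to C4, carrying two cis carbon arms of different length that must be told apart, together with the remote C1. The key step uses the fact that C4 and C5 each carry one carbon on the same face and C5 also a methyl: this is the pattern left when a two-carbon alkene is added across the α,β-bond of a 3-methylcyclohex-2-enone as a cis-fused cyclobutane and that ring is later cut between the two added carbons. The enone carbonyl then sits at C3, from where the C3 methyl, the C2=C3 alkene and the C1 isopropenyl group can be installed.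

## Logic of the disconnections

**21 ⇒ 20.** Only the carboxyl O–allyl bond is cut. The acid is kept as an allyl ester because a free acid would compete as the nucleophile in the etherification. The forward step must free the acid without hydroxide, acid or hydride, which the coumarin and the isopropenyl group would not tolerate.

**20 ⇒ 18 + 19.** The ArO–CH2 bond on the C4 arm is cut. The coumarin is brought in last because it would not survive the hydride and copper hydride steps. This removes nine carbons and the lactone from all earlier intermediates. The forward step must substitute at a β-branched primary carbon.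

**18 ⇒ 17 ⇒ 16 ⇒ 14 + 15.** The Cα–Cβ bond of the propanoate chain is cut as an olefination of a C5 aldehyde, followed by 1,4-reduction and desilylation. The chain shrinks to a one-carbon arm on C5. The forward steps must add to an aldehyde on a quaternary carbon and reduce the enoate without touching the two isolated alkenes or the allyl ester.

**14 ⇒ 13 ⇒ 12.** No skeletal bond is cut; the C5 arm is taken back to CH2OH and the silyl ether on the C4 arm is removed. This leads to a diol whose arms differ only in their surroundings. The forward silylation must choose the C4 arm (on a CH) over the neopentyl C5 arm.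

**12 ⇒ 11 ⇒ 10.** The two arm carbons are reconnected (retro glycol cleavage), which turns them into the two carbinol carbons of a cis-fused cyclobutane-1,2-diol. Two separate branches become one two-carbon unit and the cis relation of the arms becomes a ring fusion. The forward cleavage passes through 11, whose C4 aldehyde is enolisable and β,γ-unsaturated, so it must be reduced at once.

**10 ⇒ 9 ⇒ 8 ⇒ 7 ⇒ 6.** The C3–CH3 bond is cut (cross-coupling of an enol triflate) and the diol is put back under its carbonate, leading to a C3 ketone. The ketone gives access to both C3 and C1. The forward sequence must enolise towards C2 and not towards the ring-fusion carbon C4, and must keep the diol masked until the ketone is gone, because a free β-hydroxy ketone on a cyclobutane would open by retro-aldol fragmentation.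

**6 ⇒ 4 + 5.** The C1–isopropenyl bond is cut as a conjugate addition to the C3 enone. The forward step must add on the face of the cyclobutane; the substrate offers a methyl on one face and a cyclobutane CH on the other, so a chiral catalyst is given the task. It must also run without base to spare the carbonate.

**4 ⇒ 3.** The C1=C2 unsaturation is removed. The forward dehydrogenation can only go to this side because C5 is quaternary and C4 is part of the four-membered ring.

**3 ⇒ 1 + 2.** The C4–C and C5–C bonds of the cyclobutane are cut together. This leaves two commercial compounds. The forward [2+2] step must deliver C4 and C5 as one enantiomer; the cis fusion fixes their relative configuration.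

## Other disconnections considered

**Alternative 1:** The cut is the C4–C5 bond. The lactone A1, a 5,6-trans-disubstituted oxan-2-one with the isopropenyl group at the future C1 and an (E)-4-silyloxybut-2-en-2-yl group on the carbinol carbon (future C2), would be converted with a lithium amide base and a chlorosilane into its silyl ketene acetal. On warming this would contract by an Ireland–Claisen rearrangement to the cyclohexenecarboxylic acid A2.
- In its favour: C4 and the quaternary C5 would be set together in a closed, boat-like transition state, with the C1 centre and the alkene geometry as control elements.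
- Better than the chosen plan: the arms emerge already differentiated (silyl ether against carboxylic acid), where the chosen plan relies on a steric silylation. The pericyclic mechanism also needs no unprecedented enantiocontrol.
- Against it here: A1 itself carries two stereocentres and a trisubstituted E-alkene and must be made as one enantiomer, so the stereochemical problem is moved, not solved. The forced boat places the silyloxy group under the C3 methyl. The carboxyl on the quaternary carbon of A2 still needs a two-carbon homologation by reduction, olefination and conjugate reduction.
- Step economy: the end game would equal the chosen one; the front is longer, since the chosen plan reaches the cyclobutanediol stage in five steps from commercial compounds.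

**Alternative 2:** The cuts are C4–C5 and C1–C6. Oxidation of creosol A3 with a trivalent-iodine oxidant in the presence of 2-methylprop-2-en-1-ol A4 would give a mixed quinone monoketal whose tethered alkene adds across the dienone (intramolecular Diels–Alder) to the tricyclic ketal A5.
- In its favour: one operation from two cheap achiral compounds would build the ring and place the methyl-bearing alkene where it belongs.
- Better than the chosen plan: all three stereocentres, including C1, would be fixed in the right relative sense by the tether and the bridge, where the chosen plan needs a separate face-selective addition for C1. No triflate or methyl coupling is needed.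
- Against it here: nothing in the dienone or the tether offers absolute control, so A5 would be racemic and need resolution. This is worse than a catalytic asymmetric key step and equal only if the photocycloaddition has to fall back on its racemic mode.
- Further cost: the two-carbon bridge must be excised, and its ketone carbon on C1 turned into an isopropenyl group next to an epimerisable, doubly allylic C1–H. The ketal carbon ends as a lactone carbonyl on the C4 arm, so the C5 CH2–O still has to be oxidised and extended.
- Step economy: the key step is shorter, but the redox work after it makes the whole comparable or longer.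

**Alternative 3:** The cuts are C5–C6 and C3–C4. A bifunctional cinchona thiourea would catalyse the Michael addition of 3-methyltetronic acid A6 to pent-1-en-3-one A7, and an acid-mediated aldol condensation would close the cyclohexenone to the bicyclic enone lactone A8.
- Better than the chosen plan on precedent: catalytic asymmetric Michael additions of cyclic 1,3-dicarbonyl compounds to vinyl ketones are a mature reaction class, so enantiocontrol at C5 is better founded than in the chosen key step. The chemistry is thermal and scalable.
- Better than the chosen plan on the arms: the lactone carbonyl is on the C5 arm (ready for reduction to a lactol and olefination) and the CH2–O is on C4.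
- Against it here: only C5 is set. C4 would have to come from a reductive transposition of the enone (hydrazone route), whose face is steered only by C5. C1 would need an α′-functionalisation of the C2 ketone with an isopropenyl equivalent at an epimerisable position. The lactol olefination risks oxa-Michael closure.
- Comparison: two substrate-controlled centres stand against one in the chosen plan, where C4 is locked to C5 by the ring fusion; here the chosen plan is better. The step count would be about equal.

Key step: step 1

Remark: faces are named with the ring drawn so that C1→C6 run clockwise; "lower" is the face of the C4 and C5 arms in 21; Ca and Cb are the two carbons delivered by 2 (Ca on C4, Cb on C5).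
Remark: the enantiomer of the prolinol-derived oxazaborolidine that leads to 3 is chosen by trial.
Remark: 15 and MeZnCl (THF solution) are taken to be commercial.

## Route

Step 1
Reactants: 1 3-methylcyclohex-2-en-1-one; 2 vinylene carbonate
Product: 3 cis-anti-cis keto carbonate, the cyclic carbonate of (1S,6R,7S,8R)-7,8-dihydroxy-6-methylbicyclo[4.2.0]octan-2-one (ketone at C3; cyclobutane on the lower face of C4–C5; carbonate exo)
Conditions: oxazaborolidine from α,α-bis(3,5-dimethylphenyl)prolinol (the enantiomer that delivers 3) and 2,4,6-trifluorophenylboronic acid, activated with AlBr3 (50 mol%); 2 (10 equiv); CH2Cl2, −75 °C, hν (366 nm)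
Reagents that add atoms: none
Why: Proposed new method: the AlBr3-activated oxazaborolidine binds the carbonyl oxygen of 1, which moves the enone absorption to longer wavelength so that the complex is excited in preference to free 1 at 366 nm, and the bound excited enone adds 2 stepwise through a triplet 1,4-diradical; the closest known reaction type is the chiral-Lewis-acid-catalysed intermolecular [2+2] photocycloaddition of cyclohex-2-enones with simple alkenes, which has not been shown for a β-methyl enone paired with a carbonate-substituted alkene. The cyclobutane, the only ring formed, closes by recombination of the 1,4-diradical after the first intermolecular C–C bond, and it closes cis on the six-membered ring because a trans six–four fusion is strained and any trans isomer would relax through the enolisable C4–H. The absolute configuration of C4 and C5 is controlled by the catalyst, whose aryl group covers one face of the bound enone, and their relative configuration by the cis fusion, which places the C5 methyl trans to the new bond at C4. The two oxygen-bearing carbons are expected exo for steric reasons, but both are erased in step 6, so this selectivity is not critical. No regiochemical question arises because 2 is symmetric. The only selectivity the step must deliver is enantiofacial, and it is secured by low temperature and a high catalyst loading, which suppress the racemic background path of free 1.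

Step 2
Reactants: 3 keto carbonate
Product: 4 enone carbonate, the 7,8-carbonate of 7,8-dihydroxy-6-methylbicyclo[4.2.0]oct-3-en-2-one (C3 ketone, C2=C1 alkene; four stereocentres as in 3)
Conditions: IBX (2.5 equiv), 4-methoxypyridine N-oxide (2.5 equiv), DMSO, 25 °C
Reagents that add atoms: none
Why: IBX dehydrogenation of a ketone (enolisation, single-electron oxidation, loss of the β-hydrogen). Only the C2–C1 side can desaturate, because C5 is quaternary and a double bond from C4 would lie in the cyclobutane; the quaternary C5 also blocks over-oxidation to a dienone. The neutral conditions leave the β-carbonate alone.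

Step 3
Reactants: 4 enone carbonate; 5 isopropenylboronic acid pinacol ester
Product: 6 isopropenyl keto carbonate, the 7,8-carbonate of 7,8-dihydroxy-6-methyl-4-(prop-1-en-2-yl)bicyclo[4.2.0]octan-2-one (isopropenyl on C1, lower face, cis to the cyclobutane)
Conditions: [Rh(OH)((S)-binap)]2 (2.5 mol%), 5 (3 equiv), 1,4-dioxane/H2O 10:1, 40 °C
Reagents that add atoms: none
Why: Rhodium-catalysed asymmetric 1,4-addition of an alkenylboron reagent (Hayashi–Miyaura reaction): boron-to-rhodium transmetalation, insertion of the enone into the Rh–alkenyl bond and hydrolysis of the rhodium enolate. The C1 centre is set by the ligand: (S)-BINAP directs attack to the enone face that gives (S)-3-alkenylcyclohexanones from cyclohex-2-enone, which here is the lower face; the substrate's own bias should be small because the ring is nearly flat, with a methyl on one face of C5 and a tied-back cyclobutane CH on the other. The hydroxo complex needs no added base, so the carbonate is not hydrolysed while the ketone is present.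

Step 4
Reactants: 6 isopropenyl keto carbonate
Product: 8 enol triflate of 6 (OTf on C3; alkene C2=C3), via potassium enolate 7 (not isolated)
Conditions: KN(SiMe3)2 (1.1 equiv), THF, −78 °C; then N-(5-chloropyridin-2-yl)bis(trifluoromethanesulfonimide), −78 °C
Reagents that add atoms: N-(5-chloropyridin-2-yl)bis(trifluoromethanesulfonimide), O=S(=O)(N(c1ccc(Cl)cn1)S(=O)(=O)C(F)(F)F)C(F)(F)F
Why: Kinetic deprotonation and O-triflation of the enolate. The CH2 at C2 is removed faster than the ring-fusion methine C4, which is more hindered and would give an enolate exocyclic to the cyclobutane; the reactive triflating agent traps the enolate at −78 °C before it can equilibrate to the C4 enolate, the only one that could expel the β-carbonate.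

Step 5
Reactants: 8 enol triflate
Product: 10 cis-cyclobutane-1,2-diol, 2,6-dimethyl-4-(prop-1-en-2-yl)bicyclo[4.2.0]oct-2-ene-7,8-diol (methyl on C3; alkene C2=C3; both hydroxyls exo), via methylated carbonate 9 (not isolated)
Conditions: MeZnCl (2 equiv), Pd(PPh3)4 (5 mol%), THF, 50 °C; then MeOH, K2CO3, 25 °C
Reagents that add atoms: methylzinc chloride, C[Zn]Cl
Why: Negishi cross-coupling: zerovalent palladium inserts into the alkenyl C–OTf bond, methyl is transferred from zinc and reductive elimination fixes the alkene at C2=C3 with the methyl on C3. The carbonate is methanolysed only now, because with the C3 ketone gone the free cyclobutanediol can no longer open by retro-aldol fragmentation.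

Step 6
Reactants: 10 cis-cyclobutane-1,2-diol
Product: 12 cis-bis(hydroxymethyl) diol, [1,3-dimethyl-5-(prop-1-en-2-yl)cyclohex-3-ene-1,2-diyl]dimethanol (ring configuration as in 21), via dialdehyde 11 (not isolated)
Conditions: NaIO4 (1.5 equiv), THF/pH 7 phosphate buffer, 0 °C; then NaBH4, MeOH, 0 °C
Reagents that add atoms: none
Why: Periodate (Malaprade) cleavage of the cis-1,2-diol through a cyclic periodate ester breaks the Ca–Cb bond and releases the ring strain. The dialdehyde is reduced in the same flask so that its enolisable, β,γ-unsaturated C4 aldehyde has no time to epimerise or move into conjugation; C4 and C5 keep their configuration, so the two CH2OH arms are cis.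

Step 7
Reactants: 12 cis-bis(hydroxymethyl) diol
Product: 13 mono-silyl ether (OSiMe2tBu on the C4 arm; free CH2OH on C5)
Conditions: TBSCl (1.05 equiv), imidazole (2 equiv), CH2Cl2, −20 °C
Reagents that add atoms: tert-butyldimethylsilyl chloride, CC(C)(C)[Si](C)(C)Cl
Why: Silylation of the less hindered primary alcohol: the C5 CH2OH is neopentyl (on the quaternary carbon), whereas the C4 CH2OH sits on a CH, so with one equivalent at low temperature the C4 arm should react first.

Step 8
Reactants: 13 mono-silyl ether
Product: 14 aldehyde (CHO on C5; silyl ether on the C4 arm)
Conditions: DMP (1,1,1-triacetoxy-1,1-dihydro-1,2-benziodoxol-3(1H)-one, 1.3 equiv), CH2Cl2, 0 → 25 °C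
Reagents that add atoms: none
Why: Dess–Martin oxidation of a primary alcohol. The aldehyde is on a quaternary carbon, so it cannot enolise or epimerise.

Step 9
Reactants: 14 aldehyde; 15 allyl diethylphosphonoacetate
Product: 16 allyl (E)-enoate (CH=CH–CO2allyl on C5)
Conditions: 15 (1.5 equiv), LiCl, DBU, MeCN, 25 → 40 °C
Reagents that add atoms: none
Why: Horner–Wadsworth–Emmons olefination under Masamune–Roush conditions; the lithium-chelated phosphonate is acidic enough for DBU and the non-enolisable aldehyde can only add. The E-enoate is expected, and its geometry is removed in the next step.

Step 10
Reactants: 16 allyl (E)-enoate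
Product: 18 hydroxy ester, allyl 3-[2-(hydroxymethyl)-1,3-dimethyl-5-(prop-1-en-2-yl)cyclohex-3-en-1-yl]propanoate (ring configuration as in 21), via saturated silyl ether 17 (not isolated)
Conditions: Cu(OAc)2·H2O (5 mol%), 1,2-bis(diphenylphosphino)benzene (5 mol%), (MeO)2MeSiH (2 equiv), tBuOH (2 equiv), toluene, 25 °C; then TBAF, AcOH, THF, 25 °C
Reagents that add atoms: none
Why: Copper hydride 1,4-reduction: hydrocupration of the enoate and protonation of the copper enolate by tBuOH; the isolated alkenes and the allyl ester are not electrophilic enough to react. Buffered fluoride then cleaves the Si–O bond without touching the ester.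

Step 11
Reactants: 18 hydroxy ester; 19 umbelliferone (7-hydroxy-2H-chromen-2-one)
Product: 20 allyl ester of the target (umbelliferyl ether on the C4 arm)
Conditions: 19 (1.5 equiv), PPh3, DIAD, THF, 0 → 40 °C
Reagents that add atoms: none
Why: Mitsunobu etherification: the alcohol is activated as an alkoxyphosphonium ion and displaced (SN2) by the phenoxide of 19, which is acidic enough to protonate the betaine. The carbon attacked is not a stereocentre.

Step 12
Reactants: 20 allyl ester of the target
Product: 21 target, 3-[(1R,2R,5S)-1,3-dimethyl-2-{[(2-oxo-2H-chromen-7-yl)oxy]methyl}-5-(prop-1-en-2-yl)cyclohex-3-en-1-yl]propanoic acid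
Conditions: Pd(PPh3)4 (5 mol%), morpholine (5 equiv), THF, 25 °C
Reagents that add atoms: none
Why: Palladium-catalysed deallylation (Tsuji–Trost type): zerovalent palladium ionises the allyl ester to a π-allyl complex and the carboxylate, and morpholine takes up the allyl group. The neutral conditions leave the coumarin lactone, the aryl ether and both alkenes untouched.

## Compound list

1 | 3-methylcyclohex-2-en-1-one | CC1=CC(=O)CCC1 | starting material
2 | vinylene carbonate (1,3-dioxol-2-one) | O=C1OC=CO1 | starting material
3 | cis-anti-cis keto carbonate, cyclic carbonate of (1S,6R,7S,8R)-7,8-dihydroxy-6-methylbicyclo[4.2.0]octan-2-one | O=C1CCC[C@]2(C)[C@H]1[C@H]3OC(=O)O[C@H]32 | intermediate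
4 | enone carbonate (bicyclo[4.2.0]oct-3-en-2-one, stereocentres as in 3) | O=C1C=CC[C@]2(C)[C@H]1[C@H]3OC(=O)O[C@H]32 | intermediate
5 | isopropenylboronic acid pinacol ester | C=C(C)B1OC(C)(C)C(C)(C)O1 | starting material
6 | isopropenyl keto carbonate (isopropenyl on C1, cis to the cyclobutane) | C=C(C)[C@@H]1CC(=O)[C@@H]2[C@H]3OC(=O)O[C@H]3[C@]2(C)C1 | intermediate
7 | potassium C2=C3 enolate of 6 (not isolated) | C=C(C)[C@@H]1C=C([O-])[C@@H]2[C@H]3OC(=O)O[C@H]3[C@]2(C)C1.[K+] | intermediate
8 | enol triflate of 6 (OTf on C3, alkene C2=C3) | C=C(C)[C@@H]1C=C(OS(=O)(=O)C(F)(F)F)[C@@H]2[C@H]3OC(=O)O[C@H]3[C@]2(C)C1 | intermediate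
9 | methylated carbonate, cyclic carbonate of 2,6-dimethyl-4-(prop-1-en-2-yl)bicyclo[4.2.0]oct-2-ene-7,8-diol (not isolated) | C=C(C)[C@@H]1C=C(C)[C@@H]2[C@H]3OC(=O)O[C@H]3[C@]2(C)C1 | intermediate
10 | cis-cyclobutane-1,2-diol, 2,6-dimethyl-4-(prop-1-en-2-yl)bicyclo[4.2.0]oct-2-ene-7,8-diol | C=C(C)[C@@H]1C=C(C)[C@@H]2[C@@H](O)[C@@H](O)[C@]2(C)C1 | intermediate
11 | dialdehyde, cis-1,3-dimethyl-5-(prop-1-en-2-yl)cyclohex-3-ene-1,2-dicarbaldehyde (not isolated) | C=C(C)[C@@H]1C=C(C)[C@H](C=O)[C@](C)(C=O)C1 | intermediate
12 | cis-bis(hydroxymethyl) diol (ring configuration as in 21) | C=C(C)[C@@H]1C=C(C)[C@H](CO)[C@](C)(CO)C1 | intermediate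
13 | mono-silyl ether (TBS on the C4 arm) | C=C(C)[C@@H]1C=C(C)[C@H](CO[Si](C)(C)C(C)(C)C)[C@](C)(CO)C1 | intermediate
14 | aldehyde (CHO on C5, TBS ether on the C4 arm) | C=C(C)[C@@H]1C=C(C)[C@H](CO[Si](C)(C)C(C)(C)C)[C@](C)(C=O)C1 | intermediate
15 | allyl diethylphosphonoacetate | C=CCOC(=O)CP(=O)(OCC)OCC | starting material
16 | allyl (E)-enoate | C=C(C)[C@@H]1C=C(C)[C@H](CO[Si](C)(C)C(C)(C)C)[C@](C)(/C=C/C(=O)OCC=C)C1 | intermediate
17 | saturated silyl ether, allyl propanoate with TBS ether (not isolated) | C=C(C)[C@@H]1C=C(C)[C@H](CO[Si](C)(C)C(C)(C)C)[C@](C)(CCC(=O)OCC=C)C1 | intermediate
18 | hydroxy ester | C=C(C)[C@@H]1C=C(C)[C@H](CO)[C@](C)(CCC(=O)OCC=C)C1 | intermediate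
19 | umbelliferone | O=c1ccc2ccc(O)cc2o1 | starting material
20 | allyl ester of the target | C=C(C)[C@@H]1C=C(C)[C@H](COc2ccc3ccc(=O)oc3c2)[C@](C)(CCC(=O)OCC=C)C1 | intermediate
21 | 3-[(1R,2R,5S)-1,3-dimethyl-2-{[(2-oxo-2H-chromen-7-yl)oxy]methyl}-5-(prop-1-en-2-yl)cyclohex-3-en-1-yl]propanoic acid | C=C(C)[C@@H]1C=C(C)[C@H](COc2ccc3ccc(=O)oc3c2)[C@](C)(CCC(=O)O)C1 | target

## Step count and least certain steps

Total: 12 steps. Longest linear sequence: 12 steps (1 and 2 to 21); 5, 15 and 19 are commercial and enter directly.

**Step 1 (key step, Proposed new method).**
- What may go wrong: insufficient enantioface discrimination, because free 1 also absorbs and reacts racemically. The Lewis-basic carbonate of 2 may also compete for the Lewis acid or be oligomerised by it.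
- Fallback (known chemistry), setting out from 1 and 2 and coming back at 6: plain irradiation (350 nm, CH2Cl2, no catalyst) is the established racemic enone–alkene photocycloaddition. It gives 3 together with the enantiomer of 3 F1.
- Dehydrogenation as in step 2 gives 4 together with the enantiomer of 4 F2.
- The (S)-BINAP–rhodium addition of step 3 is then used as a catalyst-controlled divergent reaction on the racemate. Each enantiomer is attacked on the same absolute face, so 4 gives 6 and F2 gives the trans adduct F3 (isopropenyl anti to the cyclobutane).
- 6 and F3 are diastereomers and are separated by chromatography; the route continues from 6.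

**Step 3.**
- What may go wrong: poor facial selectivity or stalling if the substrate's own preference opposes the ligand. If any base is needed to speed up transmetalation, the carbonate may be hydrolysed and the ring opened by retro-aldol fragmentation.
- Fallback, setting out from 4 and coming back at 9: C1 is set by intramolecular syn SN2′ delivery instead of conjugate addition.
- MeMgBr/CeCl3 (THF, −78 °C) should add to the C3 carbonyl from the upper face, away from the cyclobutane carbon next to it, to give the tertiary allylic alcohol F4 (C3–OH on the lower face).
- Phenyl isocyanate converts it into the N-phenylcarbamate F5.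
- Deprotonation of the carbamate N–H (BuLi), then CuI and isopropenyllithium, give a carbamate-bound organocopper species that transfers isopropenyl to C1 on the face of the leaving group, with the alkene moving to C2=C3. This is 9, which is methanolysed as in the second half of step 5.

**Step 7.**
- What may go wrong: low site selectivity or double silylation, because the C4 arm, although not neopentyl, is itself flanked by a quaternary carbon and a substituted alkene carbon.
- Fallback, setting out from 12 and coming back at 13: the choice is made by proximity instead of steric bulk.
- I2/NaHCO3 in MeCN at 0 °C should close the C5 CH2OH onto C3 of the ring alkene (five-membered ring, Markovnikov; the C4 CH2OH could only form an oxetane or close in the anti-Markovnikov sense) to give the bridged iodo ether F6.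
- The one remaining hydroxyl is silylated (TBSCl, imidazole) to the silylated iodo ether F7.
- Zn/AcOH in EtOH regenerates the alkene and the C5 CH2OH by reductive β-elimination, giving 13.

**Step 11.**
- What may go wrong: slow displacement at the β-branched CH2 lets the alkoxyphosphonium ion decompose by elimination or be captured by the hydrazide.
- Fallback, setting out from 18 and coming back at 20: the ether is made from the aryl side. Copper-catalysed O-arylation of the alcohol with 7-iodo-2H-chromen-2-one (CuI, 3,4,7,8-tetramethyl-1,10-phenanthroline, Cs2CO3, toluene, 90 °C) forms the O–aryl bond, so the hindered carbon is not attacked. The product is 20 itself (no new compound, F0).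

## Further compounds

F1 | step 1 | enantiomer of 3, cyclic carbonate of (1R,6S,7R,8S)-7,8-dihydroxy-6-methylbicyclo[4.2.0]octan-2-one | O=C1CCC[C@@]2(C)[C@@H]1[C@@H]3OC(=O)O[C@@H]32
F2 | step 1 | enantiomer of 4 | O=C1C=CC[C@@]2(C)[C@@H]1[C@@H]3OC(=O)O[C@@H]32
F3 | step 1 | trans adduct, 1,4-adduct of F2 with isopropenyl anti to the cyclobutane | C=C(C)[C@@H]1CC(=O)[C@H]2[C@@H]3OC(=O)O[C@@H]3[C@@]2(C)C1
F4 | step 3 | tertiary allylic alcohol from 4 (C3 methyl upper, C3–OH lower, alkene C1=C2) | C[C@]1(O)C=CC[C@]2(C)[C@H]1[C@H]3OC(=O)O[C@H]32
F5 | step 3 | N-phenylcarbamate of F4 | C[C@]1(OC(=O)Nc4ccccc4)C=CC[C@]2(C)[C@H]1[C@H]3OC(=O)O[C@H]32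
F6 | step 7 | bridged iodo ether (C5 CH2–O bonded to C3, iodine on C2, free CH2OH on C4) | C=C(C)[C@@H]1[C@@H](I)[C@@]2(C)[C@H](CO)[C@](C)(CO2)C1
F7 | step 7 | silylated iodo ether (TBS ether of F6) | C=C(C)[C@@H]1[C@@H](I)[C@@]2(C)[C@H](CO[Si](C)(C)C(C)(C)C)[C@](C)(CO2)C1
F0 | step 11 | none | none
A1 | alternative 1 | 5,6-trans-6-[(E)-4-(tert-butyldimethylsilyloxy)but-2-en-2-yl]-3-methyl-5-(prop-1-en-2-yl)oxan-2-one | O=C1O[C@H](/C(C)=C/CO[Si](C)(C)C(C)(C)C)[C@@H](C(C)=C)CC1C
A2 | alternative 1 | cyclohexenecarboxylic acid with C1, C4 and C5 set | C=C(C)[C@@H]1C=C(C)[C@H](CO[Si](C)(C)C(C)(C)C)[C@](C)(C(=O)O)C1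
A3 | alternative 2 | creosol (2-methoxy-4-methylphenol) | COc1cc(C)ccc1O
A4 | alternative 2 | 2-methylprop-2-en-1-ol | C=C(C)CO
A5 | alternative 2 | tricyclic ketal adduct (bicyclo[2.2.2]octenone fused to an oxolane) | O=C2[C@@H]1C=C(C)[C@H]([C@@]2(OC)O3)[C@](C)(C3)C1
A6 | alternative 3 | 3-methyltetronic acid (4-hydroxy-3-methylfuran-2(5H)-one) | CC1=C(O)COC1=O
A7 | alternative 3 | pent-1-en-3-one | CCC(=O)C=C
A8 | alternative 3 | bicyclic enone lactone with the C5 quaternary centre | O=C1CC[C@@]2(C)C(=O)OCC2=C1C
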